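- Slowness in this flask is a matter of what happens to the reagent while the catalyst waits, so I follow the rate of target formation and ask what wears it down over the run.

the same everywhere: starting material 0.15 M; second substrate 0.200 equiv; catalyst 5 mol%; time 10 h
- green: reagent 2.00 equiv
- blue: reagent 2.50 equiv
- ochre: reagent 4.00 equiv

    starting material + reagent + catalyst → catalyst + target (k1 = 0.072 L² mol⁻² s⁻¹)
    second substrate + reagent + catalyst → catalyst + second product (k2 = 0.99 L² mol⁻² s⁻¹)
    reagent ⇌ dormant form (K3 = 13, k3 = 3.3 × 10⁻⁴ s⁻¹)

- amount of target at the end, in percent of the starting material charged for green, blue, ochre, in this order
- how the row runs (hardly changes / rises, then falls / rises all the way / falls all the way / falls, then rises)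

- "hardly changes" means that all values lie within two and a half points (for a concentration: within two and a half percent of the largest)
- run time (green): 10 h

- In green the starting rate is 0.0875 M h⁻¹, and held for 10 h it would make 5.83 times the starting material charged, so the end depends on the slowing.
- The first slowing I reckon is hiding: reagent relaxes towards the dormant form with a half-life of 0.542 h, shorter than the run, and the free share then sits near 0.0714.
- I therefore define the effective time τ, the hours at fully free reagent that give the same mean of free reagent as the run: τ = 1.44 h, of which the initial fall gives 0.726 h and the later trickle 0.714 h; it contains no charge, and in green it slows the mean rate by a factor of 6.94.
- The second substrate comes next, because its half-life of 0.086 h is shorter than the 0.58 h of the forward hiding, so I take its charge off the reagent first, a factor of 1.11 in green.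
- Starting material and reagent then leave one for one, so I use the integrated second-order law in effective time, with x = 0.420 as the pseudo-first-order exponent per equivalent of reagent.
- That law leaves 52.7% of the starting material in green, 43.8% in blue and 24.7% in ochre, so the target rises along the row: 47 percentage points, 56 points, 75 points, and the row I commit to rises all the way. In green this is a mean slowing by consumption of 1.60.
- I ignore the first step's own drain on free reagent, which at the start in green is 4.1 times smaller than the forward hiding, so my yields should lean high.
- The forecast gives 48%, 56% and 76%, a row that rises all the way, on the ground that “the target then forms slowly on the trickle of free reagent released from that reservoir”.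
- The flasks give 44.6%, 53.6% and 73.2%, a row that rises all the way, and in green my figure stands 2.7 points high. In green, half of the turnover of the first step up to 10 h is done by 0.787 h. Carried to blue at 100 h, the effective time becomes 7.87 h, the second-order law gives 97.1% of target, and blue holds 96.7% at that time.

The numbers are assumed, and the outcome is calculated.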